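**Strategy**

The plan rests on cutting the C2–C1' bond between flavanone ring C and ring B. C2 is the only stereocentre, a benzylic ether carbon β to the C4 ketone, so it can be made by adding an aryl group to C2 of a flat 7-benzyloxy-5-methoxychromone. A palladium-catalysed enantioselective 1,4-addition of an arylboronic acid does this in one operation: it joins the two halves and fixes (2S). The donor is a fully benzylated 6-arylapigenin whose ring B carries B(OH)2 para to its benzyloxy group; it is built from apigenin by C6 iodination, Suzuki coupling with a chloro-substituted linchpin and borylation. Neutral hydrogenolysis finishes the synthesis.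

Key step: step 10

Assumption: the sense of induction that t-BuPyOx shows with cyclic enones is taken to hold for chromone 13, so the (R)-ligand should give the (2S)-flavanone; a trial with phenylboronic acid settles this before 8 is committed, and the (S)-ligand is used instead if the sense proves opposite.

Remark: the C3'–C6'' biaryl axis has three ortho oxygen substituents and no defined configuration in the target; slow rotation may show in the benzylated intermediates but is of no consequence.

**Route**

Step 1
Reactants: 1 apigenin
Product: 2 7,4'-di-O-benzylapigenin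
Conditions: BnBr (2.2 equiv), K2CO3, DMF, 50 °C
Reagents that add atoms: benzyl bromide, BrCc1ccccc1
Why: Williamson ether synthesis in which the 7-OH and 4'-OH react while the 5-OH, hydrogen-bonded to the C4 carbonyl, is too weakly nucleophilic under these conditions and stays free.

Step 2
Reactants: 2 7,4'-di-O-benzylapigenin
Product: 3 6-iodo-7,4'-di-O-benzylapigenin
Conditions: BnMe3N·ICl2 (1.1 equiv), CaCO3, CH2Cl2–MeOH, rt
Reagents that add atoms: benzyltrimethylammonium dichloroiodate, C[N+](C)(C)Cc1ccccc1.Cl[I-]Cl
Why: Electrophilic aromatic iodination of the phloroglucinol-type ring A, directed to C6 by the free 5-OH ortho to it, as is usual for 5-hydroxy-7-alkoxyflavones (the 5-O-alkyl series would go to C8, which is why iodination precedes the third benzylation).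

Step 3
Reactants: 3 6-iodo-7,4'-di-O-benzylapigenin
Product: 4 6-iodo-5,7,4'-tri-O-benzylapigenin
Conditions: BnBr (1.5 equiv), K2CO3, cat. n-Bu4NI, DMF, 70 °C
Reagents that add atoms: benzyl bromide, BrCc1ccccc1
Why: Williamson ether synthesis under more forcing conditions, needed because the chelated 5-OH is flanked by iodine, and useful because it removes the only acidic proton before the organometallic steps.

Step 4
Reactants: 4 6-iodo-5,7,4'-tri-O-benzylapigenin; 5 (2-benzyloxy-5-chlorophenyl)boronic acid
Product: 6 6-(2-benzyloxy-5-chlorophenyl)-5,7,4'-tri-O-benzylapigenin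
Conditions: Pd(PPh3)4 (10 mol %), K3PO4, 5 (1.5 equiv), DMF–H2O (9:1), 85 °C
Reagents that add atoms: none
Why: Suzuki–Miyaura coupling that forms the C3'–C6'' biaryl bond at the iodide only, because triphenylphosphine-ligated zerovalent palladium does not insert into the electron-rich C–Cl bond para to the benzyloxy group, so the chloride is kept as the handle for boron.

Step 5
Reactants: 6 6-(2-benzyloxy-5-chlorophenyl)-5,7,4'-tri-O-benzylapigenin
Product: 7 pinacol boronate of the 6-arylapigenin (Bpin in place of Cl)
Conditions: B2pin2 (1.5 equiv), Pd2(dba)3 (2 mol %), XPhos (8 mol %), KOAc, 1,4-dioxane, 100 °C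
Reagents that add atoms: bis(pinacolato)diboron, CC1(C)OB(OC1(C)C)B1OC(C)(C)C(C)(C)O1
Why: Miyaura borylation in which the bulky, electron-rich biarylphosphine allows oxidative addition to the unhindered aryl chloride and the weak base KOAc prevents the product from coupling with unreacted chloride; the ester can be purified on silica.

Step 6
Reactants: 7 pinacol boronate of the 6-arylapigenin
Product: 8 flavone-bearing arylboronic acid
Conditions: NaIO4 (3 equiv), NH4OAc (3 equiv), acetone–THF–H2O, rt
Reagents that add atoms: water, O
Why: Hydrolysis of the boronic ester driven by oxidative glycol cleavage of the released pinacol to acetone, a mild buffered deprotection that leaves benzyl ethers and the flavone untouched and gives the free acid needed for transmetalation.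

Step 7
Reactants: 9 2',4',6'-trihydroxyacetophenone
Product: 10 4'-benzyloxy-2',6'-dihydroxyacetophenone
Conditions: BnBr (1.05 equiv), K2CO3 (1.1 equiv), DMF, rt
Reagents that add atoms: benzyl bromide, BrCc1ccccc1
Why: Williamson ether synthesis that selects the 4'-OH, the most acidic hydroxyl and the only one not tied to the acetyl carbonyl by a hydrogen bond.

Step 8
Reactants: 10 4'-benzyloxy-2',6'-dihydroxyacetophenone
Product: 11 4'-benzyloxy-2'-hydroxy-6'-methoxyacetophenone
Conditions: Me2SO4 (1.05 equiv), K2CO3, acetone, reflux
Reagents that add atoms: dimethyl sulfate, COS(=O)(=O)OC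
Why: O-Methylation (Williamson type) of one of two equivalent ortho hydroxyls, which stops after one methyl group because the remaining OH then holds the carbonyl in a strong chelate.

Step 9
Reactants: 11 4'-benzyloxy-2'-hydroxy-6'-methoxyacetophenone
Product: 13 7-benzyloxy-5-methoxy-4H-chromen-4-one, via enaminone 12 (not isolated)
Conditions: DMF dimethyl acetal (3 equiv), toluene, 95 °C; evaporate; conc. HCl, CH2Cl2, 40 °C
Reagents that add atoms: N,N-dimethylformamide dimethyl acetal, COC(OC)N(C)C
Why: Condensation of the methyl ketone with the amide acetal gives the enaminone, and acid then promotes an intramolecular oxa-Michael addition–elimination in which the phenol oxygen attacks the β-carbon and dimethylamine leaves, closing the pyranone ring.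

Step 10
Reactants: 8 flavone-bearing arylboronic acid; 13 7-benzyloxy-5-methoxy-4H-chromen-4-one
Product: 14 (2S)-pentabenzyl ether of the target
Conditions: Pd(OCOCF3)2 (10 mol %), (R)-t-BuPyOx (12 mol %), NH4PF6 (30 mol %), H2O (5 equiv), 13 (2 equiv, excess recovered), ClCH2CH2Cl, 60 °C
Reagents that add atoms: none
Why: Boron-to-palladium transmetalation of 8 gives a cationic aryl complex of divalent palladium held by the pyridine–oxazoline ligand, the C2=C3 bond of 13 inserts into the Pd–aryl bond so that the aryl group lands on C2, and water protonates the resulting palladium enolate, which releases the flavanone and returns the catalyst without any change of oxidation state. The closest known reaction type is the pyridine–oxazoline/palladium-catalysed asymmetric conjugate addition of arylboronic acids to 2-unsubstituted chromones, which gives flavanones. No ring is closed here; the existing pyranone ring is only saturated. The C2 stereocentre is set in the insertion step by the tert-butyl group of the ligand, which shields one face of the bound chromone, and the (R)-ligand is chosen to give 2S. The step needs facial selectivity, supplied by the ligand, and site selectivity for 13 over the flavone enone inside 8, which is secured because the flavone β-carbon already carries an aryl group and is both hindered and deactivated. The boron of 8 has no ortho substituent and sits para to a benzyloxy group, so transmetalation should be fast, and the base-free medium keeps ring C of the product from opening to the chalcone.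

Step 11
Reactants: 14 (2S)-pentabenzyl ether of the target
Product: 15 target CNP0332590.1
Conditions: H2 (1 atm), 10% Pd/C, EtOAc–THF (1:1), rt, stopped when uptake ends
Reagents that add atoms: none
Why: Catalytic hydrogenolysis of the five benzyl ethers under neutral conditions, which leaves the methyl ether, both carbonyl groups and the base-labile C2 stereocentre unchanged.

**Compound list**

1 | apigenin | O=c1cc(-c2ccc(O)cc2)oc2cc(O)cc(O)c12 | starting material
2 | 7,4'-di-O-benzylapigenin | O=c1cc(-c2ccc(OCc3ccccc3)cc2)oc2cc(OCc3ccccc3)cc(O)c12 | intermediate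
3 | 6-iodo-7,4'-di-O-benzylapigenin | O=c1cc(-c2ccc(OCc3ccccc3)cc2)oc2cc(OCc3ccccc3)c(I)c(O)c12 | intermediate
4 | 6-iodo-5,7,4'-tri-O-benzylapigenin | O=c1cc(-c2ccc(OCc3ccccc3)cc2)oc2cc(OCc3ccccc3)c(I)c(OCc3ccccc3)c12 | intermediate
5 | (2-benzyloxy-5-chlorophenyl)boronic acid | OB(O)c1cc(Cl)ccc1OCc1ccccc1 | starting material
6 | 6-(2-benzyloxy-5-chlorophenyl)-5,7,4'-tri-O-benzylapigenin | O=c1cc(-c2ccc(OCc3ccccc3)cc2)oc2cc(OCc3ccccc3)c(-c3cc(Cl)ccc3OCc3ccccc3)c(OCc3ccccc3)c12 | intermediate
7 | 6-[2-benzyloxy-5-(4,4,5,5-tetramethyl-1,3,2-dioxaborolan-2-yl)phenyl]-5,7,4'-tri-O-benzylapigenin | O=c1cc(-c2ccc(OCc3ccccc3)cc2)oc2cc(OCc3ccccc3)c(-c3cc(B4OC(C)(C)C(C)(C)O4)ccc3OCc3ccccc3)c(OCc3ccccc3)c12 | intermediate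
8 | {4-benzyloxy-3-[5,7-bis(benzyloxy)-2-(4-benzyloxyphenyl)-4-oxo-4H-chromen-6-yl]phenyl}boronic acid | O=c1cc(-c2ccc(OCc3ccccc3)cc2)oc2cc(OCc3ccccc3)c(-c3cc(B(O)O)ccc3OCc3ccccc3)c(OCc3ccccc3)c12 | intermediate
9 | 2',4',6'-trihydroxyacetophenone | CC(=O)c1c(O)cc(O)cc1O | starting material
10 | 4'-benzyloxy-2',6'-dihydroxyacetophenone | CC(=O)c1c(O)cc(OCc2ccccc2)cc1O | intermediate
11 | 4'-benzyloxy-2'-hydroxy-6'-methoxyacetophenone | CC(=O)c1c(O)cc(OCc2ccccc2)cc1OC | intermediate
12 | (E)-1-(4-benzyloxy-2-hydroxy-6-methoxyphenyl)-3-(dimethylamino)prop-2-en-1-one | CN(C)/C=C/C(=O)c1c(O)cc(OCc2ccccc2)cc1OC | intermediate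
13 | 7-benzyloxy-5-methoxy-4H-chromen-4-one | COc1cc(OCc2ccccc2)cc2occc(=O)c12 | intermediate
14 | (2S)-7-benzyloxy-2-{4-benzyloxy-3-[5,7-bis(benzyloxy)-2-(4-benzyloxyphenyl)-4-oxo-4H-chromen-6-yl]phenyl}-5-methoxychroman-4-one | COc1cc(OCc2ccccc2)cc2c1C(=O)C[C@@H](c1ccc(OCc3ccccc3)c(-c3c(OCc4ccccc4)cc4oc(-c5ccc(OCc6ccccc6)cc5)cc(=O)c4c3OCc3ccccc3)c1)O2 | intermediate
15 | (2S)-2-{3-[5,7-dihydroxy-2-(4-hydroxyphenyl)-4-oxo-4H-chromen-6-yl]-4-hydroxyphenyl}-7-hydroxy-5-methoxychroman-4-one | COc1cc(O)cc2c1C(=O)C[C@@H](c1ccc(O)c(-c3c(O)cc4oc(-c5ccc(O)cc5)cc(=O)c4c3O)c1)O2 | target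

**Summary**

Total step count: 11. Longest linear sequence: 8 steps (steps 1–6, 10 and 11, from apigenin); the chromone branch (steps 7–9) joins at step 10.

Steps most likely to fail:

1. Step 10. The bulky aryl–palladium species may insert the electron-rich 5,7-dialkoxychromone so slowly that protodeboronation of 8 takes over, or facial selectivity may erode with so large a donor. The fallback reverses the order of the two C–C bond formations and sets out from chromone 13. The same palladium/pyridine–oxazoline catalyst, which tolerates aryl chlorides, adds the small, commercial (4-benzyloxy-3-chlorophenyl)boronic acid (OB(O)c1ccc(OCc2ccccc2)c(Cl)c1) to give (2S)-7-benzyloxy-2-(4-benzyloxy-3-chlorophenyl)-5-methoxychroman-4-one F1. Miyaura borylation of its chloride (Pd2(dba)3, XPhos, B2pin2, KOAc, dioxane, 90 °C) gives the pinacol boronate (2S)-7-benzyloxy-2-[4-benzyloxy-3-(4,4,5,5-tetramethyl-1,3,2-dioxaborolan-2-yl)phenyl]-5-methoxychroman-4-one F2. Suzuki–Miyaura coupling of F2 with iodide 4 (Pd(OAc)2, SPhos, anhydrous CsF, dioxane, 80 °C) then comes back to the route at 14. Because the stereocentre now meets base, only weak or anhydrous bases are used and the enantiomeric purity would have to be checked after each of the two steps.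

2. Step 4. Transmetalation at the palladium centre on C6, flanked by two benzyloxy groups, may be slow, so that protodeboronation of 5 or protodeiodination of 4 competes; a more active ligand would risk insertion into the C–Cl bond and oligomerisation. The fallback replaces the boron donor by a zinc donor and sets out from iodide 4. 2-Bromo-4-chlorophenol is benzylated (BnBr, K2CO3, DMF) to 1-benzyloxy-2-bromo-4-chlorobenzene F3. Bromine–lithium exchange (n-BuLi, THF, −78 °C), which leaves the chloride alone, followed by ZnCl2 gives (2-benzyloxy-5-chlorophenyl)zinc chloride F4. Negishi coupling of F4 with 4 (Pd(PPh3)4, THF, 50 °C) runs without water or base and returns to the route at 6.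

3. Step 11. Cleavage of the hindered benzyl ether on the 5-oxygen of the flavone may be incomplete, and prolonged exposure may cause over-reduction (hydrogenolysis of the benzylic C2–O1 bond of ring C or saturation of the flavone C2=C3 bond). The fallback uses Lewis-acid debenzylation instead of hydrogen and sets out from 14: BCl3 with pentamethylbenzene as benzyl cation scavenger in CH2Cl2 at −78 °C, quenched cold with MeOH, should give 15 directly. At this temperature the aryl methyl ether, although peri to the carbonyl, is expected to survive, and no reducing agent is present. No new compound is made.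

**Further compounds**

F1 | step 10 | (2S)-7-benzyloxy-2-(4-benzyloxy-3-chlorophenyl)-5-methoxychroman-4-one | COc1cc(OCc2ccccc2)cc2c1C(=O)C[C@@H](c1ccc(OCc3ccccc3)c(Cl)c1)O2
F2 | step 10 | (2S)-7-benzyloxy-2-[4-benzyloxy-3-(4,4,5,5-tetramethyl-1,3,2-dioxaborolan-2-yl)phenyl]-5-methoxychroman-4-one | COc1cc(OCc2ccccc2)cc2c1C(=O)C[C@@H](c1ccc(OCc3ccccc3)c(B3OC(C)(C)C(C)(C)O3)c1)O2
F3 | step 4 | 1-benzyloxy-2-bromo-4-chlorobenzene | Clc1ccc(OCc2ccccc2)c(Br)c1
F4 | step 4 | (2-benzyloxy-5-chlorophenyl)zinc chloride | Cl[Zn]c1cc(Cl)ccc1OCc1ccccc1
F0 | step 11 | none | none
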